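**Retrosynthetic overview**

1. Ring A is opened as in the chalcone-synthase step: retro-Claisen of the acylphloroglucinol gives a tetraketide ester (ring B dihydrocinnamoyl starter plus three acetate units), held as a 2-pyranone lactone.
2. That pyranone already carries the dihydropyran ring. Cutting the C–C bond beside the ketone leaves a bicyclic pyranopyranone (triketide plus C5 unit) and an ortho-prenylated methyl dihydrocinnamate.
3. The pyranopyranone is cut by retro-cycloetherification and retro-prenylation to triacetic acid lactone and isoprene (prenyl-cation logic of the prenyltransferase/cyclase pair).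
4. Order of ring formation: dihydropyran ring first, under acid, before any acid-sensitive prenyl group exists; aromatic ring A last, under base, in the same flask as the fragment coupling. Ring B is bought.

Assumption: the target has no stereocentre and no stereogenic double bond, so the achiral compound itself is the required single species; salts (phenoxides, enolates) and tautomers of a numbered compound are not numbered separately.

**Route**

Step 1
Reactants: 1 triacetic acid lactone (4-hydroxy-6-methyl-2H-pyran-2-one); 2 isoprene
Product: 4 2,2,7-trimethyl-3,4-dihydro-2H,5H-pyrano[4,3-b]pyran-5-one, via 3-prenyl pyranone 3 (not isolated)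
Conditions: isoprene (3 equiv), Amberlyst 15 (sulfonic acid resin, cat.), THF–heptane, 70 °C, sealed vessel; chromatography to remove the minor 4-pyranone isomer
Reagents that add atoms: none
Why: Acid-catalysed prenylation/cycloetherification (Friedel–Crafts-type C-alkylation, then Markovnikov hydroalkoxylation), a known reaction type for 4-hydroxycoumarins, 4-hydroxy-2-pyranones and phenols: the prenyl cation from protonated isoprene attacks C3 of 1, the only strongly nucleophilic carbon, to give 3, whose olefin is protonated to the tertiary cation and trapped by the neighbouring 4-OH, so the pyran oxygen sits on the carbon that becomes the para-oxygenated carbon of ring A; no stereocentre is formed.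

Step 2
Reactants: 5 methyl 3-(4-hydroxyphenyl)propanoate; 6 prenyl bromide (1-bromo-3-methylbut-2-ene)
Product: 7 methyl 3-[4-hydroxy-3-(3-methylbut-2-en-1-yl)phenyl]propanoate
Conditions: NaH (1.05 equiv), toluene, 0 °C; then 6 (1.1 equiv), rt
Reagents that add atoms: none
Why: Ortho-selective C-alkylation of a phenoxide in a non-polar medium (Claisen C-alkylation): the tightly ion-paired sodium phenoxide of 5 suspended in toluene reacts with the allylic bromide through the carbon ortho to oxygen (para is blocked) and rearomatises by tautomerisation, while the ester is untouched by the weakly basic phenoxide; no stereocentre is formed.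

Step 3
Reactants: 4 2,2,7-trimethyl-3,4-dihydro-2H,5H-pyrano[4,3-b]pyran-5-one; 7 methyl 3-[4-hydroxy-3-(3-methylbut-2-en-1-yl)phenyl]propanoate
Product: 10 1-(5,7-dihydroxy-2,2-dimethyl-3,4-dihydro-2H-chromen-6-yl)-3-[4-hydroxy-3-(3-methylbut-2-en-1-yl)phenyl]propan-1-one (CNP0080516.0), via acylated pyranone 8 (not isolated), via ring-opened keto ester 9 (not isolated)
Conditions: 4 (2.2 equiv), LiN(iPr)2 (2.2 equiv), THF, −78 °C; add lithium phenoxide of 7 (7 + 1.0 equiv LiN(iPr)2), −78 → 0 °C; then Mg(OMe)2 (8 equiv), MeOH, 65 °C; 1 M HCl, 0 °C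
Reagents that add atoms: none
Why: Proposed new method: the lithiated 7-methyl group of 4 (a vinylogous ester enolate, formed cleanly because the pyranone carbon between the two oxygenated carbons is blocked) is C-acylated by ester 7 in a crossed Claisen condensation to give 8, a lactone-masked 3,5,7-triketo acid whose 3-oxygen is already the pyran ether; methoxide then opens the lactone reversibly to the Z-configured keto ester 9, and the magnesium-chelated 1,3-diketone carbon attacks the ester carbonyl held cis to it across the ring double bond (6-exo Claisen/Dieckmann closure), after which loss of methoxide and enolisation give the aromatic ring irreversibly and drain the equilibrium toward 10 with the acyl group between two hydroxyls and the ether oxygen para to it; the closest known reaction type is the Mg(OMe)2-mediated conversion of 6-(2-oxoalkyl)-4-hydroxy-2-pyranones (masked triketo esters) into acylphloroglucinols, the laboratory counterpart of the chalcone-synthase Claisen cyclisation, and the ester in 9 is no less electrophilic than the enolised beta-keto ester of that precedent; the whole sequence is basic, so the ring B prenylphenol survives, and no stereocentre is formed.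

**Compound list**

1 | triacetic acid lactone (4-hydroxy-6-methyl-2H-pyran-2-one) | CC1=CC(O)=CC(=O)O1 | starting material
2 | isoprene (2-methylbuta-1,3-diene) | C=CC(C)=C | starting material
3 | 4-hydroxy-6-methyl-3-(3-methylbut-2-en-1-yl)-2H-pyran-2-one | CC1=CC(O)=C(CC=C(C)C)C(=O)O1 | intermediate
4 | 2,2,7-trimethyl-3,4-dihydro-2H,5H-pyrano[4,3-b]pyran-5-one | CC1=CC2=C(CCC(C)(C)O2)C(=O)O1 | intermediate
5 | methyl 3-(4-hydroxyphenyl)propanoate | COC(=O)CCc1ccc(O)cc1 | starting material
6 | prenyl bromide (1-bromo-3-methylbut-2-ene) | CC(C)=CCBr | starting material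
7 | methyl 3-[4-hydroxy-3-(3-methylbut-2-en-1-yl)phenyl]propanoate | COC(=O)CCc1ccc(O)c(CC=C(C)C)c1 | intermediate
8 | 7-{4-[4-hydroxy-3-(3-methylbut-2-en-1-yl)phenyl]-2-oxobutyl}-2,2-dimethyl-3,4-dihydro-2H,5H-pyrano[4,3-b]pyran-5-one | CC(C)=CCc1cc(CCC(=O)CC2=CC3=C(CCC(C)(C)O3)C(=O)O2)ccc1O | intermediate
9 | methyl 2-{6-[4-hydroxy-3-(3-methylbut-2-en-1-yl)phenyl]-2,4-dioxohexyl}-6,6-dimethyl-5,6-dihydro-4H-pyran-3-carboxylate | COC(=O)C1=C(CC(=O)CC(=O)CCc2ccc(O)c(CC=C(C)C)c2)OC(C)(C)CC1 | intermediate
10 | 1-(5,7-dihydroxy-2,2-dimethyl-3,4-dihydro-2H-chromen-6-yl)-3-[4-hydroxy-3-(3-methylbut-2-en-1-yl)phenyl]propan-1-one (achiral) | CC(C)=CCc1cc(CCC(=O)c2c(O)cc3c(c2O)CCC(C)(C)O3)ccc1O | target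

**Step count and risks**

Total step count: 3. Longest linear sequence: 2 steps (1 → 4 → 10, or 5 → 7 → 10).

Steps most likely to fail, most risky first:

Step 3. The lithiated pyranone may acylate a plain methyl ester sluggishly, and the lactone opening/Claisen closure on a 4-alkoxy-2-pyranone is unproven. The fallback sets out from 2 and 6 and comes back to the route at 10. Isoprene 2 and commercial 2,4,6-trihydroxyacetophenone with Amberlyst 15 give 1-(5,7-dihydroxy-2,2-dimethyl-3,4-dihydro-2H-chromen-6-yl)ethan-1-one F1, separated from its 8-acetyl isomer. Prenyl bromide 6 and commercial 4-hydroxybenzaldehyde in aqueous KOH give 4-hydroxy-3-(3-methylbut-2-en-1-yl)benzaldehyde F2. Claisen–Schmidt condensation of the two (KOH, EtOH–H2O) gives (E)-1-(5,7-dihydroxy-2,2-dimethyl-3,4-dihydro-2H-chromen-6-yl)-3-[4-hydroxy-3-(3-methylbut-2-en-1-yl)phenyl]prop-2-en-1-one F3. Hydrogenation of that chalcone with RhCl(PPh3)3 (1 atm H2, benzene–EtOH) reduces the disubstituted enone olefin much faster than the trisubstituted prenyl olefin and gives 10. In this sequence the acid step is over before the ring B prenyl group is brought in.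

Step 1. Cyclisation of 3 can also close on the lactone carbonyl oxygen (4-pyranone isomer), and O-prenylation or double prenylation may lower the yield. The fallback sets out from 1 and comes back at 4. Compound 1 and 3-methylbut-2-enal with catalytic ethylenediammonium diacetate (EtOAc, 60 °C) undergo Knoevenagel condensation and oxa-6π electrocyclisation to give 2,2,7-trimethyl-2H,5H-pyrano[4,3-b]pyran-5-one F4 regioselectively. Hydrogenation of its disubstituted pyran olefin (H2, 1 atm, Pd/C, EtOAc) gives 4.

Step 2. O-alkylation and double C-alkylation compete with the ortho C-alkylation. The fallback sets out from 5 and comes back at 7. Compound 5 with allyl bromide and K2CO3 in acetone gives methyl 3-[4-(prop-2-en-1-yloxy)phenyl]propanoate F5. Aromatic Claisen rearrangement (neat, 200 °C) gives methyl 3-[4-hydroxy-3-(prop-2-en-1-yl)phenyl]propanoate F6. Cross-metathesis with 2-methylbut-2-ene (second-generation Grubbs catalyst, RuCl2(=CHPh)(H2IMes)(PCy3), CH2Cl2, 40 °C) turns the allyl group into the prenyl group of 7.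

**Further compounds**

F1 | step 3 | 1-(5,7-dihydroxy-2,2-dimethyl-3,4-dihydro-2H-chromen-6-yl)ethan-1-one | CC(=O)c1c(O)cc2c(c1O)CCC(C)(C)O2
F2 | step 3 | 4-hydroxy-3-(3-methylbut-2-en-1-yl)benzaldehyde | CC(C)=CCc1cc(C=O)ccc1O
F3 | step 3 | (E)-1-(5,7-dihydroxy-2,2-dimethyl-3,4-dihydro-2H-chromen-6-yl)-3-[4-hydroxy-3-(3-methylbut-2-en-1-yl)phenyl]prop-2-en-1-one | CC(C)=CCc1cc(/C=C/C(=O)c2c(O)cc3c(c2O)CCC(C)(C)O3)ccc1O
F4 | step 1 | 2,2,7-trimethyl-2H,5H-pyrano[4,3-b]pyran-5-one | CC1=CC2=C(C=CC(C)(C)O2)C(=O)O1
F5 | step 2 | methyl 3-[4-(prop-2-en-1-yloxy)phenyl]propanoate | COC(=O)CCc1ccc(OCC=C)cc1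
F6 | step 2 | methyl 3-[4-hydroxy-3-(prop-2-en-1-yl)phenyl]propanoate | COC(=O)CCc1ccc(O)c(CC=C)c1
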